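Readings and results stem from a simulated flask for substances that don't exist.

The midnight run stops with substrate still present: from 10.0 h on, substrate stays near 41.1% and product near 37.0%. That product lies close to the partner charge of 0.38 equiv, so one partner appears to make one product, and partner is the limiting reagent there.

| setting | midnight | spring | east | south-west | west |
|---|---|---|---|---|---|
| substrate | 0.68 M | 0.68 M | 0.68 M | 0.68 M | 0.68 M |
| partner | 0.38 equiv | 2.1 equiv | 0.700 equiv | 1.40 equiv | 2.80 equiv |
| initiator | 10 mol% | 10 mol% | 10 mol% | 10 mol% | 10 mol% |
| remark | run made earlier | run made earlier |  |  |  |
| time |  |  | 40 h | 40 h | 40 h |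

| run | time / h | substrate / % | product / % |
|---|---|---|---|
| midnight | 2.50 | 51.6 | 38.5 |
| midnight | 4.00 | 45.7 | 39.5 |
| midnight | 6.00 | 43.5 | 37.8 |
| midnight | 10.0 | 41.1 | 37.0 |
| midnight | 15.0 | 41.1 | 37.1 |
| midnight | 30.0 | 42.6 | 38.6 |
| spring | 5.00 | 0 | 97.5 |
| spring | 10.0 | 1.7 | 98.4 |
| spring | 15.0 | 0 | 99.0 |
| spring | 20.0 | 0.4 | 98.7 |
| spring | 25.0 | 0.4 | 97.8 |
| spring | 30.0 | 0 | 99.2 |

(standard deviation of a reading: 1 percentage point)

1. part of the substrate that has reacted at the end, east
2. part of the substrate that has reacted at the end, south-west
3. part of the substrate that has reacted at the end, west
4. what raising the equivalents of partner from its lowest to its highest value here does to the part of the substrate that has reacted (changes below 5 percentage points count as none) (it rises / no change / it falls)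



The midnight balance has a gap: charge that is neither substrate nor product. Averaged over the last three readings, it is

gap = 20.8%, beside twice the initiator loading, 20.0%.

The spring run, with partner in excess, reads substrate 0% and product 97.5% at 5.00 h. Its gap there is 2.50%, less than the midnight one.

The reckoning here therefore treats the gap as a drain of a flask short of partner, and adds the two drains for such a flask. For east:

partner + twice the loading = 90.0%

This sum, capped at the whole charge, is the spend: the part of the substrate expected to react by the end.

The weak link is whether the gap is a constant sum or a share of what remains. In the midnight run it reads 9.90% at 2.50 h, about half of its final value, and it stops growing by 10.0 h with substrate at 41.1%. The midnight loss ends with so much substrate present that it is read as following a clock of its own, so for a flask short of partner it is taken as a constant sum tied to the initiator. East runs 40 h, longer than that clock needs.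

Uncapped, the sum is 160% for south-west and 300% for west, so both should react completely. The rise from east to west is then 10 percentage points, against a margin of 5 points.

The forecast gives 80%, 99.5% and 99.5%, with the trend "it rises". For east it stands below the spend, on its reading of “roughly one third of leftover substrate in that form”.

The flask gives 89.9%, 100% and 100%, and the trend is "it rises".

    substrate + second chain carrier → released group + first chain carrier (k = 17000 /M/s)
    released group → by-product carried off (k = 0.370 /min)
    initiator → 2 initiating radical (k = 0.00620 /min)
    substrate + initiating radical → capped initiator + first chain carrier (k = 24000 /M/s)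
    partner + first chain carrier → product + second chain carrier (k = 86000 /M/min)
    partner + released group ⇌ idle adduct, settled at all times (K = 5.30 /M)
    2 second chain carrier → ended chains A (k = 2.40 × 10⁸ /M/s)
    2 first chain carrier → ended chains B (k = 2.00 × 10⁷ /M/s)

East gives 89.9% beside the spend of 90.0%, with ended chains B at 19.9% of the substrate charged, each counted as the two it holds. West ends with substrate at 0% and partner at 65%. Its neighbour is the same flask with partner cut to 0.700 equiv, where the spend is 90.0% and the flask gives 89.9%. There partner ends at 0%, product at 70.0%, ended chains B at 19.9% and substrate at 10%.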